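## Structural features

The target 21 is a 2-hydroxy-1,4-naphthoquinone in which quinone ring A (C1 to C4, closed by the fusion atoms C4a and C8a) is fused to benzene ring B, and ring B carries methoxy groups on C5, C6 and C8 and a single hydrogen on C7. C3 bears a 2-acetoxypropyl chain whose carbinol carbon is the only stereocentre, (S); no stereocentres stand next to each other, and the one present is separated from ring A by a methylene group, so it cannot be lost by enolisation and is best taken from the chiral pool. The fragile groups are the secondary acetate (it survives neither organometallic reagents nor aqueous alkali), the acidic vinylogous-acid hydroxyl on C2 (it competes with the side-chain alcohol in acylation and exposes ring A to oxidative degradation in alkali), the peri methoxy groups on C5 and C8 (cleaved by chelating Lewis acids) and the electron-rich ring B (a strong one-electron oxidant would turn its 5,8-dimethoxy pair into a second quinone). The real difficulty is the orientation and substitution of ring A: both rings are unsymmetrical, so the oxygen on C2 must face C8 and the side chain on C3 must face C5, and C2=C3 is a fully substituted double bond with one oxygen and one carbon substituent. The plan exploits that C2=C3 is the only non-aromatic carbon–carbon double bond and that its neighbours C1 and C4 are carbonyl carbons attached to the adjacent ring B atoms C8a and C4a. Taken back to carbinols, C1 and C4 can each carry one half of that double bond as a vinyl group, an ethyl enol ether olefin on C1 and an alkyl-substituted olefin on C4, and ring A can be closed between them by olefin metathesis. Since both carbinols are oxidised afterwards, their configuration does not matter, and the two different vinyl units can be attached one after the other, which settles the orientation.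

## Logic of the disconnections

21 ⇒ 19 (through 20). The bond cut is the acyl–oxygen bond of the side-chain ester. It comes off first because this ester tolerates none of the carbanion or hydroxide chemistry needed earlier; without it the side-chain oxygen can travel as a silyl ether. The forward step must tell the secondary alcohol from the acidic C2 hydroxyl. This is met by acylating both (20) and hydrolysing the far more labile C2 ester in the same flask.

19 ⇒ 18 ⇒ 17. First the O–Si bond is cut, then the C2–O bond of the vinylogous ester (ethoxy in place of hydroxy). The C2 oxygen has to enter as an ethyl enol ether for the ring closure, and the silyl ether is what carried the side chain through it. The gain is that 17 has no acidic or nucleophilic group. The demand is one of order: hydrolysis must precede desilylation, because a free side-chain alkoxide next to the C2 ethoxy group would displace it and close a dihydrofuran ring. The hydrolysis must also spare the aryl methyl ethers and the silyl ether.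

17 ⇒ 15 (through 16). The carbonyl groups at C1 and C4 are taken back to secondary carbinols. Carbinols are what carbonyl additions deliver, and they are compatible with a ruthenium alkylidene where an ene-dione would not be. The gain is that configuration at C1 and C4 becomes irrelevant: every isomer, and any half-oxidised material, funnels through 16. The demand is a neutral oxidant selective for benzylic, allylic alcohols that leaves ring B alone.

15 ⇒ 14. The C2=C3 bond is cut, each carbon receiving a terminal methylene. This is the only ring bond that is not attached to ring B, and cutting it turns ring A into two different vinyl groups on ortho carbinols. The gain is one ring, with no stereochemistry to control. The demand is heavy: a metathesis that forms a tetrasubstituted olefin bearing an alkoxy group, without acid and without hydride-induced isomerisation of the carbinols.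

14 ⇒ 10 + 12 (12 from 11). The C1–C2 bond is cut as a carbonyl addition of an acyl anion equivalent to the masked formyl group of 10. This places the enol ether, and therefore the C2 oxygen, on the carbon next to C8a. The demand is that the lactol opens under the basic conditions and that the acid-labile product is isolated under neutral conditions.

10 ⇒ 6 + 5 (through 7, 8 and 9). The C4a–C4 bond is cut as the addition of an aryl anion to an enal. This bond decides the orientation of ring A: the carbon that is metallated is the one flanked by the formyl carbon and a methoxy group, so the alkyl-bearing olefin ends up on the C5 side. The gain is that ring B is bought intact with all three methoxy groups. The demand is regioselective metallation at that carbon and not between the two other methoxy groups, and 1,2-addition to the enal.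

5 ⇒ 4 ⇒ 3 ⇒ 2 ⇒ 1. The exocyclic C=CH2 bond is cut (α-methylenation of an aldehyde), then the aldehyde is traced to a hydroxamate, the silyl ether to the alcohol, and the open chain to the lactone. The stereocentre is bought, and the five-carbon chain already has the right length. The demands are modest: the C–O bond at the stereocentre must never be broken, and the hydroxy amide must be silylated before it relactonises.

## Other disconnections considered

Alternative 1: The cut removes both aryl–carbon bonds of ring A (C8a–C1 and C4a–C4) and leaves C2–C3 for a later condensation.
- Forward step: CsF would release the aryne A4 from the silyl triflate A2. The enolate of the β-ketoester A3 adds, the aryl anion closes onto the ketone, and fragmentation of the four-membered alkoxide inserts the arene into the ketone-to-methylene bond, giving A1. A base-induced Claisen-type closure (C3 onto the ester carbon C2) and aerobic oxidation at C1 would then lead to 18.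
- In favour: the insertion and its extension to 2-hydroxynaphthoquinones are known reaction types. The C2 oxygen and the C3 alkyl group are placed by the connectivity of A3, and no hindered olefin has to be forced.
- Against: both termini of A4 carry an ortho methoxy group, so the polarisation that normally steers the nucleophile cancels to first order. Only the more remote C6 methoxy group distinguishes the two ends. A1 could therefore be accompanied by the isomer in which ring A is turned round relative to ring B, which would be hard to separate and to tell apart. A2 also needs several steps from a phenol, and A3 about three from 1.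
- Comparison: on structure the chosen plan is safer, because it fixes the orientation of ring A by the order of two different additions. On mechanism the alternative is the better: it rests on precedented chemistry, whereas step 7 does not. On step economy the alternative is also the better, at roughly eight steps in its longest line against eleven.

Alternative 2: The cut removes C4a–C5 and C8–C8a, so ring B is built and ring A is bought as a benzoquinone.
- Forward step: the unsubstituted double bond of the quinone A6 would add the oxygenated diene A7. Loss of the silyl and methoxy groups from the former ketene-acetal carbon and enolisation would give the hydroquinone A5.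
- In favour: the orientation is predictable. The C2 methoxy group of A6 weakens the C4 carbonyl by vinylogous-ester conjugation, so the C1 carbonyl directs the methoxy-bearing diene terminus to the future C4a and the ketene-acetal carbon becomes C8. The step is a thermal pericyclic reaction of a well-understood class and needs no metal.
- Against: A7 is a hydrolytically labile, tetra-oxygenated diene with a geometry problem at its methoxy-bearing terminus. In the adduct the C5 methoxy group sits β to the C4 carbonyl, so β-elimination competes with the wanted enolisation and would aromatise ring B without that substituent. A5 still needs oxidation, methylation of the chelated C8 hydroxyl and hydrolysis of the C2 methyl ether, which would also cleave the acetate. A6 must itself be made with the stereocentre, so the problem of differentiating C2 and C3 is only moved into its synthesis.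
- Comparison: on structure the chosen plan is better, because ring B is bought complete and never touched. On mechanism the alternative is the better, its key step being firmly precedented. On step economy the two are about equal once A6 and the four or more steps after A5 are counted.

Alternative 3: The cut removes C3–C4, C1–C2 and C4–C4a, so ring A is assembled from a two-carbon aryl ketene unit and an alkyne.
- Forward step: irradiation of the diazoketone A9 would give, by Wolff rearrangement, an aryl ketene. Its [2+2] addition to the siloxyalkyne A10 gives a 4-arylcyclobutenone, whose four-electron ring opening and six-electron electrocyclisation onto the arene close ring A as the naphthol A8.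
- In favour: the polarity of ketene and ynol ether dictates oxygen on C2, alkyl on C3 and hydroxyl on C4. Only one ortho position of the aryl group carries hydrogen, so the orientation towards ring B is fixed as well. On this point the alternative is the equal of the chosen plan. The C2 oxygen arrives as a silyl ether that falls together with the side-chain silyl ether, so no vinylogous ester has to be hydrolysed. The longest line would be about eight steps, which is better than eleven, and the key step is a known reaction type, which is also better.
- Against: it requires a diazoketone and a photochemical step. The electrocyclisation must break the aromaticity of a crowded, electron-rich ring. A8 is a peri-substituted, very electron-rich naphthol prone to autoxidation, and A10 is moisture-sensitive and comes from ynolate chemistry. C1 arrives as C–H and must still be oxidised to the quinone, which is routine and about equal to the double carbinol oxidation of the chosen plan.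
- Comparison: the chosen plan uses only polar additions and one catalytic thermal step and avoids diazo and photochemistry. Its key step is the less certain of the two.

Key step: step 7

Remark: bicyclic compounds are named with the ring numbering of the target (oxygen substituent on C2, side chain on C3, methoxy groups on C5, C6 and C8); the carbinol centres at C1 and C4 are formed without control and carried as mixtures, so they are left undefined in names and SMILES, and organolithium species are drawn as covalent monomers.

## Route

Step 1
Reactants: 1 (S)-γ-valerolactone [(5S)-5-methyldihydrofuran-2(3H)-one]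
Product: 2 (4S)-4-hydroxy-N-methoxy-N-methylpentanamide
Conditions: MeNH(OMe)·HCl, i-PrMgCl, THF, −20 → 0 °C; aq. NH4Cl
Reagents that add atoms: N,O-dimethylhydroxylamine hydrochloride, CNOC.Cl
Why: Aminolysis of the lactone by the chloromagnesium amide (Weinreb amide formation) cleaves the acyl–oxygen bond only, so the carbinol centre keeps its (S) configuration; 2 is silylated at once because it can relactonise.

Step 2
Reactants: 2 (4S)-4-hydroxy-N-methoxy-N-methylpentanamide
Product: 3 (4S)-4-(tert-butyldimethylsilyloxy)-N-methoxy-N-methylpentanamide
Conditions: TBSCl, imidazole, DMF, 0 °C → rt
Reagents that add atoms: tert-butyldimethylsilyl chloride, CC(C)(C)[Si](C)(C)Cl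
Why: Standard O-silylation of a secondary alcohol; the silyl ether is chosen because it should survive the organolithium steps, the metathesis, MnO2 and dilute alkali, and it is removed by fluoride without touching the C–O bond of the stereocentre.

Step 3
Reactants: 3 (4S)-4-(tert-butyldimethylsilyloxy)-N-methoxy-N-methylpentanamide
Product: 4 (4S)-4-(tert-butyldimethylsilyloxy)pentanal
Conditions: i-Bu2AlH, THF, −78 °C; H2O, aq. potassium sodium tartrate
Reagents that add atoms: none
Why: Weinreb amide reduction: the chelated tetrahedral aluminium adduct is stable at low temperature and releases the aldehyde only on work-up, so over-reduction should not occur.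

Step 4
Reactants: 4 (4S)-4-(tert-butyldimethylsilyloxy)pentanal
Product: 5 (4S)-4-(tert-butyldimethylsilyloxy)-2-methylenepentanal
Conditions: 37% aq. CH2O, pyrrolidine (10 mol %), EtCO2H (10 mol %), i-PrOH, 45 °C
Reagents that add atoms: formaldehyde, C=O
Why: Amine-catalysed α-methylenation (Mannich condensation followed by elimination of the amine); the silyloxy group is γ to the formyl group, so neither epimerisation nor β-elimination is expected, and 5 is used promptly because 2-substituted acroleins polymerise.

Step 5
Reactants: 6 2,4,5-trimethoxybenzaldehyde; 5 (4S)-4-(tert-butyldimethylsilyloxy)-2-methylenepentanal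
Product: 10 3-[(4S)-4-(tert-butyldimethylsilyloxy)pent-1-en-2-yl]-4,5,7-trimethoxy-1,3-dihydroisobenzofuran-1-ol (lactol; mixture at C1 and C3; in equilibrium with its open hydroxy aldehyde), via α-amino alkoxide 7 (not isolated), via aryllithium 8 (not isolated), via dilithium adduct 9 (not isolated)
Conditions: 6 (1.5 equiv), LiN(Me)CH2CH2NMe2 (from Me(H)NCH2CH2NMe2 + n-BuLi), THF, −20 °C; n-BuLi (1.1 equiv per 6), −20 °C; 5 (1.0 equiv), −78 → 0 °C; H2O
Reagents that add atoms: none
Why: α-Amino alkoxide-directed ortho-lithiation: the lithium amide masks the formyl group, the alkoxide with its chelating dimethylaminoethyl arm delivers n-BuLi to the neighbouring ring C–H that is also acidified by the adjacent methoxy group, and the aryllithium adds 1,2 to the enal. On aqueous work-up the hemiaminal collapses and the freed formyl group is trapped by the new hydroxyl as the lactol; the new carbinol centre (future C4) is uncontrolled and need not be controlled.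

Step 6
Reactants: 10 3-[(4S)-4-(tert-butyldimethylsilyloxy)pent-1-en-2-yl]-4,5,7-trimethoxy-1,3-dihydroisobenzofuran-1-ol; 11 ethyl vinyl ether
Product: 14 2-ethoxy-1-{2-[(4S)-4-(tert-butyldimethylsilyloxy)-1-hydroxy-2-methylenepentyl]-3,4,6-trimethoxyphenyl}prop-2-en-1-ol (mixture of diastereomers at both carbinols), via 1-ethoxyvinyllithium 12 (not isolated), via ring-opened aldehyde alkoxide 13 (not isolated)
Conditions: 11, t-BuLi, THF, −78 → 0 °C; then 10 (0.3 equiv relative to 12), −78 → 0 °C; H2O; filtration through basic Al2O3
Reagents that add atoms: none
Why: α-Lithiation of the vinyl ether gives an acyl anion equivalent; its first equivalent deprotonates the lactol, which opens to the non-enolisable aryl aldehyde, and a second adds to the formyl group (organolithium addition to a lactol). The second carbinol centre (future C1) is again uncontrolled, and 14 is kept away from acid because of its enol ether.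

Step 7
Reactants: 14 2-ethoxy-1-{2-[(4S)-4-(tert-butyldimethylsilyloxy)-1-hydroxy-2-methylenepentyl]-3,4,6-trimethoxyphenyl}prop-2-en-1-ol
Product: 15 3-[(S)-2-(tert-butyldimethylsilyloxy)propyl]-2-ethoxy-5,6,8-trimethoxy-1,4-dihydronaphthalene-1,4-diol (mixture of diastereomers at C1 and C4)
Conditions: RuCl2(=CH-C6H4-2-O-i-Pr)(H2ITol) (10 mol %; H2ITol = 1,3-bis(2-methylphenyl)imidazolidin-2-ylidene), PhMe (0.01 M, degassed, base-washed glass), 80 °C, Ar sparge
Reagents that add atoms: none
Why: Proposed new method: ring-closing metathesis to a tetrasubstituted olefin that carries an alkoxy group is not documented; the closest known reaction types are the closure of ortho-bis(1-hydroxyallyl)benzenes to 1,4-dihydronaphthalene-1,4-diols, the closure of acyclic 1,1-disubstituted alkyl and silyl enol ethers onto monosubstituted olefins, and the closure of all-carbon tetrasubstituted olefins with carbene ligands of reduced ortho bulk, from which the bis(2-methylphenyl) catalyst is taken. After initiation (loss of the chelating styrenyl ether) the 14-electron ruthenium alkylidene is expected to load on the all-carbon 1,1-disubstituted olefin at C3 with loss of ethylene, the tethered disubstituted alkylidene then adds across the methylene terminus of the enol ether in an intramolecular [2+2] cycloaddition, and cycloreversion of the ruthenacyclobutane releases C2=C3 and a ruthenium methylidene. Entry through the enol ether, giving a Fischer-type alkylidene held next to the second olefin, would converge on the same ruthenacyclobutane. Ring A is thus closed as a six-membered, benzo-fused cyclohexa-1,4-diene at its only non-aromatic double bond, the ortho relationship of C4a and C8a holding the two vinyl groups within bonding distance. No stereocentre is created: C1 and C4 enter as mixtures and are erased in step 8, and the (S) centre lies outside the reacting olefin. Ring closure must win over intermolecular metathesis, which dilution and the reluctance of 1,1-disubstituted olefins to homodimerise should secure, while the orientation of ring A is not at stake because steps 5 and 6 fixed it. The catalyst must survive the enol ether, which a 1,1-disubstituted enol ether permits because it cannot form the inert [Ru]=CH(OR) species that monosubstituted vinyl ethers give, and the medium must stay neutral and free of ruthenium hydrides so that the allylic carbinols are neither ionised nor isomerised to ketones. Continuous removal of ethylene supplies the driving force for a ring that is nearly free of strain.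

Step 8
Reactants: 15 3-[(S)-2-(tert-butyldimethylsilyloxy)propyl]-2-ethoxy-5,6,8-trimethoxy-1,4-dihydronaphthalene-1,4-diol
Product: 17 3-[(S)-2-(tert-butyldimethylsilyloxy)propyl]-2-ethoxy-5,6,8-trimethoxy-1,4-naphthoquinone, via hydroquinone 16 (not isolated)
Conditions: MnO2 (activated, excess), CH2Cl2, rt
Reagents that add atoms: none
Why: MnO2 oxidation of benzylic, allylic alcohols: the first oxidation gives a hydroxy enone that should aromatise to the hydroquinone, which MnO2 takes on to the quinone, so every diastereomer of 15 converges on 17 (stereoconvergent oxidation). The neutral heterogeneous oxidant should spare ring B, the silyl ether and the enol ether oxygen.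

Step 9
Reactants: 17 3-[(S)-2-(tert-butyldimethylsilyloxy)propyl]-2-ethoxy-5,6,8-trimethoxy-1,4-naphthoquinone
Product: 18 3-[(S)-2-(tert-butyldimethylsilyloxy)propyl]-2-hydroxy-5,6,8-trimethoxy-1,4-naphthoquinone
Conditions: NaOH (0.5 M aq.), THF, Ar, rt → 40 °C; then 1 M HCl to pH 3
Reagents that add atoms: sodium hydroxide (supplies the C2 oxygen), [Na+].[OH-]
Why: Hydrolysis of a vinylogous ester by conjugate addition–elimination of hydroxide at C2; the product is held as its delocalised anion, which resists further attack, and the aryl methyl ethers and the secondary silyl ether are inert to dilute alkali. Air is excluded to avoid Hooker-type oxidative degradation, and the side chain is still silylated so that no alkoxide can displace the ethoxy group intramolecularly.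

Step 10
Reactants: 18 3-[(S)-2-(tert-butyldimethylsilyloxy)propyl]-2-hydroxy-5,6,8-trimethoxy-1,4-naphthoquinone
Product: 19 2-hydroxy-3-[(S)-2-hydroxypropyl]-5,6,8-trimethoxy-1,4-naphthoquinone
Conditions: HF·pyridine, pyridine, THF, 0 °C → rt (polypropylene vessel)
Reagents that add atoms: none
Why: Fluoride-induced cleavage of the Si–O bond (silyl ether deprotection); the buffered, mildly acidic medium keeps the hydroxyquinone protonated and unreactive, and the C–O bond of the stereocentre is not touched.

Step 11
Reactants: 19 2-hydroxy-3-[(S)-2-hydroxypropyl]-5,6,8-trimethoxy-1,4-naphthoquinone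
Product: 21 3-[(S)-2-acetoxypropyl]-2-hydroxy-5,6,8-trimethoxy-1,4-naphthoquinone (target), via bis-acetate 20 (not isolated)
Conditions: Ac2O, pyridine, DMAP (cat.), CH2Cl2, 0 °C → rt; then aq. NaHCO3, THF, rt; 1 M HCl to pH 4
Reagents that add atoms: acetic anhydride, CC(=O)OC(C)=O
Why: DMAP-catalysed acylation esterifies the secondary alcohol and, unavoidably, the acidic C2 hydroxyl; the C2 acetate is a vinylogous mixed anhydride and should be hydrolysed by bicarbonate far faster than the secondary alkyl acetate, and attack at its acyl carbon or at C2 gives the same hydroxyquinone. Only O–acyl bonds are made and broken, so the (S) centre is unaffected.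

## Compound list

1 | (S)-γ-valerolactone | C[C@H]1CCC(=O)O1 | starting material
2 | (4S)-4-hydroxy-N-methoxy-N-methylpentanamide | C[C@H](O)CCC(=O)N(C)OC | intermediate
3 | (4S)-4-(tert-butyldimethylsilyloxy)-N-methoxy-N-methylpentanamide | C[C@H](O[Si](C)(C)C(C)(C)C)CCC(=O)N(C)OC | intermediate
4 | (4S)-4-(tert-butyldimethylsilyloxy)pentanal | C[C@H](O[Si](C)(C)C(C)(C)C)CCC=O | intermediate
5 | (4S)-4-(tert-butyldimethylsilyloxy)-2-methylenepentanal | C[C@H](O[Si](C)(C)C(C)(C)C)CC(=C)C=O | intermediate
6 | 2,4,5-trimethoxybenzaldehyde | COc1cc(OC)c(C=O)cc1OC | starting material
7 | lithium α-amino alkoxide from 6 and lithium N,N,N′-trimethylethylenediamide (not isolated) | COc1cc(OC)c(C(O[Li])N(C)CCN(C)C)cc1OC | intermediate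
8 | ring-lithiated α-amino alkoxide, lithium on the carbon between the masked formyl group and the neighbouring methoxy group (not isolated) | COc1cc(OC)c(C(O[Li])N(C)CCN(C)C)c([Li])c1OC | intermediate
9 | dilithium adduct of 8 with 5 (not isolated) | COc1cc(OC)c(C(O[Li])N(C)CCN(C)C)c(C(O[Li])C(=C)C[C@H](C)O[Si](C)(C)C(C)(C)C)c1OC | intermediate
10 | 3-[(4S)-4-(tert-butyldimethylsilyloxy)pent-1-en-2-yl]-4,5,7-trimethoxy-1,3-dihydroisobenzofuran-1-ol | COc1cc(OC)c2c(c1OC)C(C(=C)C[C@H](C)O[Si](C)(C)C(C)(C)C)OC2O | intermediate
11 | ethyl vinyl ether | C=COCC | starting material
12 | 1-ethoxyvinyllithium (not isolated) | [Li]C(=C)OCC | intermediate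
13 | lithium (4S)-4-(tert-butyldimethylsilyloxy)-1-(2-formyl-3,5,6-trimethoxyphenyl)-2-methylenepentan-1-olate (not isolated) | COc1cc(OC)c(C=O)c(C(O[Li])C(=C)C[C@H](C)O[Si](C)(C)C(C)(C)C)c1OC | intermediate
14 | 2-ethoxy-1-{2-[(4S)-4-(tert-butyldimethylsilyloxy)-1-hydroxy-2-methylenepentyl]-3,4,6-trimethoxyphenyl}prop-2-en-1-ol | C=C(OCC)C(O)c1c(OC)cc(OC)c(OC)c1C(O)C(=C)C[C@H](C)O[Si](C)(C)C(C)(C)C | intermediate
15 | 3-[(S)-2-(tert-butyldimethylsilyloxy)propyl]-2-ethoxy-5,6,8-trimethoxy-1,4-dihydronaphthalene-1,4-diol | COc1cc(OC)c2c(c1OC)C(O)C(C[C@H](C)O[Si](C)(C)C(C)(C)C)=C(OCC)C2O | intermediate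
16 | 3-[(S)-2-(tert-butyldimethylsilyloxy)propyl]-2-ethoxy-5,6,8-trimethoxynaphthalene-1,4-diol (not isolated) | COc1cc(OC)c2c(O)c(OCC)c(C[C@H](C)O[Si](C)(C)C(C)(C)C)c(O)c2c1OC | intermediate
17 | 3-[(S)-2-(tert-butyldimethylsilyloxy)propyl]-2-ethoxy-5,6,8-trimethoxy-1,4-naphthoquinone | COc1cc(OC)c2c(c1OC)C(=O)C(C[C@H](C)O[Si](C)(C)C(C)(C)C)=C(OCC)C2=O | intermediate
18 | 3-[(S)-2-(tert-butyldimethylsilyloxy)propyl]-2-hydroxy-5,6,8-trimethoxy-1,4-naphthoquinone | COc1cc(OC)c2c(c1OC)C(=O)C(C[C@H](C)O[Si](C)(C)C(C)(C)C)=C(O)C2=O | intermediate
19 | 2-hydroxy-3-[(S)-2-hydroxypropyl]-5,6,8-trimethoxy-1,4-naphthoquinone | COc1cc(OC)c2c(c1OC)C(=O)C(C[C@H](C)O)=C(O)C2=O | intermediate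
20 | 2-acetoxy-3-[(S)-2-acetoxypropyl]-5,6,8-trimethoxy-1,4-naphthoquinone (not isolated) | COc1cc(OC)c2c(c1OC)C(=O)C(C[C@H](C)OC(C)=O)=C(OC(C)=O)C2=O | intermediate
21 | 3-[(S)-2-acetoxypropyl]-2-hydroxy-5,6,8-trimethoxy-1,4-naphthoquinone | COc1cc(OC)c2c(c1OC)C(=O)C(C[C@H](C)OC(C)=O)=C(O)C2=O | target

## Step count and least certain steps

Total step count: 11. Longest linear sequence: 11 steps (1 to 21); 6 and 11 are bought and enter at steps 5 and 6.

Step 7 (key step). The catalytic cycle is most likely to stall where a disubstituted ruthenium alkylidene must add to a second 1,1-disubstituted olefin. The ruthenacyclobutane would carry two adjacent fully substituted carbons, each next to an ortho-substituted benzylic carbinol. Slow turnover at 80 °C then gives time for decomposition of the catalyst to hydride species, which isomerise the allylic carbinols to ketones. Loss of water from the product is also possible but harmless, since it converges in the oxidation. RuCl2(=CHPh)(PCy3)(H2IMes) (second-generation Grubbs catalyst) would be run as the comparison.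
Fallback (known chemistry; sets out from 10 and comes back at 18): 10 is treated with CH2=CHMgBr in place of 12 to give the vinyl diol F1. Ring closure of F1 with RuCl2(=CHPh)(PCy3)(H2IMes) in CH2Cl2 at 40 °C now has to form only a trisubstituted all-carbon olefin and should give the dihydronaphthalenediol F2. MnO2 would oxidise this to the 2-unsubstituted quinone F3. Alkaline H2O2 (Na2CO3, aqueous THF, 0 °C) would epoxidise the quinone double bond to the quinone epoxide F4. Dilute aqueous NaOH would then isomerise F4 to 18 (opening of the oxirane and loss of water), the oxygen necessarily ending on the carbon that carried hydrogen. The enol ether is given up, but the order of the two additions, and with it the orientation of ring A, is kept.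

Step 5. The most likely failure is metallation at the wrong ring position, the C–H between the two other methoxy groups, which is also doubly activated. Incomplete metallation is the second risk, since it leaves butyllithium to add to the enal. Both follow from relying on kinetic direction by the amino alkoxide.
Fallback (sets out from enal 5 as the unchanged partner, replaces 6 by a bromoarene and comes back at 8): commercial 3-bromo-4,5-dimethoxybenzaldehyde F5 would undergo Baeyer–Villiger oxidation (mCPBA, CH2Cl2) to the aryl formate F6. Methanolysis (K2CO3, MeOH) would give 3-bromo-4,5-dimethoxyphenol F7, and O-methylation (MeI, K2CO3, acetone) 1-bromo-2,3,5-trimethoxybenzene F8. Vilsmeier–Haack formylation (POCl3, DMF), directed para to one methoxy group and ortho to another, should give 2-bromo-3,4,6-trimethoxybenzaldehyde F9. Addition of LiN(Me)CH2CH2NMe2 would mask its formyl group as the bromo α-amino alkoxide F10, and bromine–lithium exchange with n-BuLi at −78 °C would give 8 with the metal on the required carbon by construction.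

Step 6. The lactol alkoxide may open only slowly, so that addition stalls and forcing conditions degrade the vinyllithium. During isolation the enol ether can be hydrolysed, or a neighbouring hydroxyl can add to it, if any acid is present.
Fallback (sets out from 10 and comes back at 14): oxidation of the lactol with MnO2 would give the phthalide F11. Addition of one equivalent of 12 at −78 °C stops at the ketone stage because the tetrahedral adduct is a stable hemiketal alkoxide, giving the α-ethoxy enone F12 (in equilibrium with its cyclic hemiketal). 1,2-Reduction with i-Bu2AlH at −78 °C would return 14.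

Step 8. Loss of water from 15 before or during oxidation would aromatise ring A to a naphthol, which MnO2 converts slowly and with oxidative coupling as a side path. The doubly benzylic, enol-ether-activated carbinols ionise easily.
Fallback (sets out from 15 and comes back at 17): the dehydration is made deliberate with catalytic pyridinium p-toluenesulfonate in CH2Cl2, giving the C1 naphthol F13 and possibly its C4 regioisomer F14. Both have a free para position and would be oxidised to 17 with Fremy's salt, (KSO3)2NO, in buffered aqueous acetone.

## Further compounds

F1 | step 7 | 1-{2-[(4S)-4-(tert-butyldimethylsilyloxy)-1-hydroxy-2-methylenepentyl]-3,4,6-trimethoxyphenyl}prop-2-en-1-ol | C=CC(O)c1c(OC)cc(OC)c(OC)c1C(O)C(=C)C[C@H](C)O[Si](C)(C)C(C)(C)C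
F2 | step 7 | 3-[(S)-2-(tert-butyldimethylsilyloxy)propyl]-5,6,8-trimethoxy-1,4-dihydronaphthalene-1,4-diol (target numbering) | COc1cc(OC)c2c(c1OC)C(O)C(C[C@H](C)O[Si](C)(C)C(C)(C)C)=CC2O
F3 | step 7 | 3-[(S)-2-(tert-butyldimethylsilyloxy)propyl]-5,6,8-trimethoxy-1,4-naphthoquinone (target numbering) | COc1cc(OC)c2c(c1OC)C(=O)C(C[C@H](C)O[Si](C)(C)C(C)(C)C)=CC2=O
F4 | step 7 | 2,3-epoxy-3-[(S)-2-(tert-butyldimethylsilyloxy)propyl]-5,6,8-trimethoxy-2,3-dihydro-1,4-naphthoquinone (target numbering) | COc1cc(OC)c2c(c1OC)C(=O)C1(C[C@H](C)O[Si](C)(C)C(C)(C)C)OC1C2=O
F5 | step 5 | 3-bromo-4,5-dimethoxybenzaldehyde | COc1cc(C=O)cc(Br)c1OC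
F6 | step 5 | 3-bromo-4,5-dimethoxyphenyl formate | COc1cc(OC=O)cc(Br)c1OC
F7 | step 5 | 3-bromo-4,5-dimethoxyphenol | COc1cc(O)cc(Br)c1OC
F8 | step 5 | 1-bromo-2,3,5-trimethoxybenzene | COc1cc(OC)c(OC)c(Br)c1
F9 | step 5 | 2-bromo-3,4,6-trimethoxybenzaldehyde | COc1cc(OC)c(C=O)c(Br)c1OC
F10 | step 5 | lithium α-amino alkoxide from F9 and lithium N,N,N′-trimethylethylenediamide | COc1cc(OC)c(C(O[Li])N(C)CCN(C)C)c(Br)c1OC
F11 | step 6 | 3-[(4S)-4-(tert-butyldimethylsilyloxy)pent-1-en-2-yl]-4,5,7-trimethoxyisobenzofuran-1(3H)-one | COc1cc(OC)c2c(c1OC)C(C(=C)C[C@H](C)O[Si](C)(C)C(C)(C)C)OC2=O
F12 | step 6 | 2-ethoxy-1-{2-[(4S)-4-(tert-butyldimethylsilyloxy)-1-hydroxy-2-methylenepentyl]-3,4,6-trimethoxyphenyl}prop-2-en-1-one | C=C(OCC)C(=O)c1c(OC)cc(OC)c(OC)c1C(O)C(=C)C[C@H](C)O[Si](C)(C)C(C)(C)C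
F13 | step 8 | 3-[(S)-2-(tert-butyldimethylsilyloxy)propyl]-2-ethoxy-5,6,8-trimethoxynaphthalen-1-ol (target numbering) | COc1cc(OC)c2c(O)c(OCC)c(C[C@H](C)O[Si](C)(C)C(C)(C)C)cc2c1OC
F14 | step 8 | 3-[(S)-2-(tert-butyldimethylsilyloxy)propyl]-2-ethoxy-5,6,8-trimethoxynaphthalen-4-ol (target numbering) | COc1cc(OC)c2cc(OCC)c(C[C@H](C)O[Si](C)(C)C(C)(C)C)c(O)c2c1OC
A1 | alternative 1 | methyl 2-{2-[(S)-4-(tert-butyldimethylsilyloxy)pentanoyl]-3,4,6-trimethoxyphenyl}acetate | COC(=O)Cc1c(OC)cc(OC)c(OC)c1C(=O)CC[C@H](C)O[Si](C)(C)C(C)(C)C
A2 | alternative 1 | 3,4,6-trimethoxy-2-(trimethylsilyl)phenyl trifluoromethanesulfonate | COc1cc(OC)c(OS(=O)(=O)C(F)(F)F)c([Si](C)(C)C)c1OC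
A3 | alternative 1 | methyl (S)-6-(tert-butyldimethylsilyloxy)-3-oxoheptanoate | COC(=O)CC(=O)CC[C@H](C)O[Si](C)(C)C(C)(C)C
A4 | alternative 1 | 3,4,6-trimethoxybenzyne | COC1=CC(OC)=C(OC)C#C1
A5 | alternative 2 | 3-[(S)-2-acetoxypropyl]-2,5,6-trimethoxynaphthalene-1,4,8-triol | COc1cc(O)c2c(c1OC)c(O)c(C[C@H](C)OC(C)=O)c(OC)c2O
A6 | alternative 2 | 3-[(S)-2-acetoxypropyl]-2-methoxy-1,4-benzoquinone | COC1=C(C[C@H](C)OC(C)=O)C(=O)C=CC1=O
A7 | alternative 2 | 1,3,4-trimethoxy-1-(trimethylsilyloxy)buta-1,3-diene | COC=C(OC)C=C(OC)O[Si](C)(C)C
A8 | alternative 3 | 3-[(S)-2-(tert-butyldimethylsilyloxy)propyl]-4-hydroxy-5,6,8-trimethoxy-2-(triisopropylsilyloxy)naphthalene (target numbering) | COc1cc(OC)c2cc(O[Si](C(C)C)(C(C)C)C(C)C)c(C[C@H](C)O[Si](C)(C)C(C)(C)C)c(O)c2c1OC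
A9 | alternative 3 | 2-diazo-1-(2,4,5-trimethoxyphenyl)ethanone | COc1cc(OC)c(C(=O)C=[N+]=[N-])cc1OC
A10 | alternative 3 | (S)-4-(tert-butyldimethylsilyloxy)-1-(triisopropylsilyloxy)pent-1-yne | CC(C)[Si](OC#CC[C@H](C)O[Si](C)(C)C(C)(C)C)(C(C)C)C(C)C
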